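**Plan**

- Retrosynthesis: the C5 ketone is taken back to an allylic silyl ether. The lactone bond C7a–O1 is cut and O1 returned to C6 (1,3-allylic shift), O1 is then excised from C2–C6 (Baeyer–Villiger), and two C3–O bonds are restored as a ketal. The bicyclo[2.2.2]octenone so exposed is cut at C3a–C4 and C5–C6.
- Enabling feature: C2, C3, C3a, C7a, C7 and C6 (numbering: lactone O1, carbonyl C2, C3, quaternary C3a, C4, ketone C5, alkene C6=C7, oxygenated C7a) are the six carbons of a catechol ring that already carries farnesyl at C3a. Only C4–C5 is added, as a silyl vinyl ether, across C3a and C6; O1 is inserted afterwards.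
- Forward: 2,6-dibromophenol is C-farnesylated, O-alkylated with the three-carbon acid, and its second bromine turned into OH. Oxidative dearomatisation closes a spiro-dioxanone and the [4+2] closes the carbocycle C3a–C4–C5–C6–C7–C7a. SmI2 removes the ketal, oxygen is inserted, the bridged lactone contracts to the cis-fused γ-lactone, and the enone is unveiled.
- Stereochemistry: a chiral aryl-λ3-iodane sets the ketal carbon; the ketal steers the diene face and thereby C3a; C7a follows from a suprafacial carboxylate shift that the C3 tether forces to be cis; the C5 carbinol centre is oxidised away.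

Key step: step 5

Conventions: farnesyl = (2E,6E)-3,7,11-trimethyldodeca-2,6,10-trien-1-yl; TBS = tert-butyldimethylsilyl; labels C2–C7a are the target's ring atoms and are used for all intermediates.

Assumption: the (R,R)-configured iodane is taken to give the (6R)-ketal and the enol ether to add to the dienone face that carries the ether oxygen (anti to the acyloxy oxygen). Only the product of these two senses survives ketal removal, so if one of them is the opposite the (S,S)-iodane is used and nothing else changes.

**Route**

Step 1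
Reactants: 1 2,6-dibromophenol; 2 (2E,6E)-farnesyl bromide
Product: 4 2-bromo-6-[(2E,6E)-farnesyl]phenol, via lithium 2-bromo-6-lithiophenolate 3 (not isolated)
Conditions: n-BuLi (2.1 equiv), THF, −78 °C; CuBr·SMe2 (0.2 equiv), then 2, −78 → 0 °C; aq HCl
Reagents that add atoms: n-butyllithium, [Li]CCCC (the lithium atoms of 3 only; none remain in 4)
Why: Deprotonation and a single bromine–lithium exchange (the second bromine of the electron-rich dianion should be inert at −78 °C) give the O,C-dilithio species, whose aryl carbanion is allylated at the primary carbon of 2 by copper-assisted SN2 substitution with the E-alkenes untouched, and the symmetry of 1 removes any regiochemical choice.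

Step 2
Reactants: 4 2-bromo-6-[(2E,6E)-farnesyl]phenol; 5 β-propiolactone (oxetan-2-one)
Product: 6 3-{2-bromo-6-[(2E,6E)-farnesyl]phenoxy}propanoic acid
Conditions: t-BuOK (1.05 equiv), THF, 0 °C; then 5 (1.3 equiv), 0 → 25 °C; aq HCl
Reagents that add atoms: none
Why: The potassium phenoxide opens the β-lactone at its CH2–O carbon (SN2 with alkyl–oxygen cleavage, the classical route to 3-aryloxypropanoic acids), and since the only oxygen of 4 is the one flanked by bromine and farnesyl the tether can go nowhere else.

Step 3
Reactants: 6 3-{2-bromo-6-[(2E,6E)-farnesyl]phenoxy}propanoic acid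
Product: 8 3-{2-hydroxy-6-[(2E,6E)-farnesyl]phenoxy}propanoic acid, via pinacol arylboronate 7 (not isolated)
Conditions: B2pin2 (1.5 equiv), Pd(dppf)Cl2 (5 mol%), KOAc (4 equiv), 1,4-dioxane, 90 °C; filter through Celite; then H2O2 (30% aq), NaOH, THF–H2O, 0 °C; aq HCl
Reagents that add atoms: hydrogen peroxide, OO (phenolic oxygen of 8); bis(pinacolato)diboron, CC1(C)OB(OC1(C)C)B1OC(C)(C)C(C)(C)O1 (boryl group of 7 only)
Why: Miyaura borylation of the aryl bromide followed by alkaline peroxide oxidation of the C–B bond (1,2-aryl shift from boron to oxygen) turns Br into OH, the hydroperoxide anion being unable to epoxidise the unactivated trisubstituted alkenes while the acid travels as its carboxylate.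

Step 4
Reactants: 9 (2R,2'R)-2,2'-[(2-iodo-1,3-phenylene)bis(oxy)]bis[N-(2,4,6-trimethylphenyl)propanamide]
Product: 10 (2R,2'R)-2,2'-{[2-(diacetoxy-λ3-iodanyl)-1,3-phenylene]bis(oxy)}bis[N-(2,4,6-trimethylphenyl)propanamide]
Conditions: AcOOH (32 wt% in AcOH), AcOH, 25 °C; evaporate, triturate (hexane–Et2O)
Reagents that add atoms: peracetic acid, CC(=O)OO; acetic acid, CC(O)=O
Why: Oxidation of an aryl iodide by peracetic acid with ligand exchange for acetate is the standard preparation of (diacetoxyiodo)arenes, leaves the lactamide stereocentres untouched, and is run in a separate flask so that no peracid ever meets the triene.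

Step 5
Reactants: 8 3-{2-hydroxy-6-[(2E,6E)-farnesyl]phenoxy}propanoic acid; 10 chiral (diacetoxy)-λ3-iodane; 11 tert-butyldimethyl(vinyloxy)silane
Product: 13 (1S,2R,4S,8S)-8-(tert-butyldimethylsilyloxy)-1-[(2E,6E)-farnesyl]spiro[bicyclo[2.2.2]oct-5-ene-2,2'-[1,3]dioxane]-3,4'-dione, via spiro-lactone dienone 12 (not isolated)
Conditions: 10 (1.1 equiv), CH2Cl2–(CF3)2CHOH (4:1), −20 °C; then NaHCO3 (solid), 11 (10 equiv), −20 → 25 °C
Reagents that add atoms: none
Why: Proposed new method: Ligand exchange of the phenol at iodine and 6-exo-trig attack of the carboxylate oxygen on the ether-bearing ring carbon, with loss of iodoarene 9, should give dienone 12, an electron-poor diene whose δ-carbon (C3a, bearing farnesyl) takes the nucleophilic CH2 of 11 while its α-carbon (C6) takes the oxygenated carbon in an asynchronous endo [4+2]. The closest known reactions are the enantioselective aryl-λ3-iodane spirolactonisation of 3-(2-hydroxyphenoxy)propanoic acids with in-flask Diels–Alder capture and the inverse-demand addition of enol ethers to dimethyl-ketal masked o-benzoquinones; new is their union with a stoichiometric preformed iodane on a dienone alkylated at the reacting terminus. Two rings close: the 1,3-dioxan-4-one by the 6-exo-trig spirocyclisation and the carbocycle C3a–C4–C5–C6–C7–C7a by the suprafacial intermolecular cycloaddition, which also creates the bicyclo[2.2.2]octenone. The ketal carbon is set by the lactamide iodane (reagent control), C3a and C6 by the ketal centre, which sends the dienophile to the face of the ether oxygen, and C5 by the endo rule (silyloxy syn to the new alkene), a centre that is later oxidised away. Regiochemistry follows the polarisation of the dienone (largest LUMO coefficient at the δ-carbon, largest HOMO coefficient at the CH2 of the enol ether), so the unsubstituted carbon meets the hindered terminus. Chemoselectivity rests on ligand exchange at the phenol being far faster than any attack of the iodane on unactivated alkenes, on the alkyl group at C3a blocking the γ,δ-alkene that serves as dienophile in self-dimerisation, and on neutralising the acetic acid before the enol ether is added.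

Step 6
Reactants: 13 spiro-ketal cycloadduct
Product: 14 (1S,4R,7S)-7-(tert-butyldimethylsilyloxy)-4-[(2E,6E)-farnesyl]bicyclo[2.2.2]oct-5-en-2-one
Conditions: SmI2 (5 equiv), THF–MeOH (10:1), −78 → 0 °C
Reagents that add atoms: none
Why: Two successive ketyl-mediated α-C–O cleavages (first the acyloxy, then the alkoxy leaving group, each followed by protonation of the samarium enolate at C3) should strip the ketal as 3-hydroxypropanoic acid, the known SmI2 deoxygenation of masked o-benzoquinone adducts, while the β-silyloxy group is safe because enolisation toward the bridgehead is forbidden and no skeletal stereocentre is touched.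

Step 7
Reactants: 14 bicyclo[2.2.2]octenone
Product: 15 (1S,5R,8S)-8-(tert-butyldimethylsilyloxy)-5-[(2E,6E)-farnesyl]-2-oxabicyclo[3.2.2]non-6-en-3-one
Conditions: (Me3SiO)2 (2.5 equiv), SnCl4 (0.3 equiv), trans-cyclohexane-1,2-diamine (0.3 equiv), 4 Å molecular sieves, CH2Cl2, 0 → 25 °C
Reagents that add atoms: bis(trimethylsilyl) peroxide, C[Si](C)(C)OO[Si](C)(C)C
Why: Baeyer–Villiger oxidation with the silyl peroxide and a diamine-tempered tin Lewis acid, a system made for β,γ-unsaturated bicyclic ketones, should insert oxygen on the side of the secondary allylic bridgehead C6 (a better migrating group than the neopentyl-type C3 methylene) with retention at C6 and without an electrophilic peracid that would epoxidise the triene.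

Step 8
Reactants: 15 bridged allylic lactone
Product: 16 (3aR,5S,7aR)-5-(tert-butyldimethylsilyloxy)-3a-[(2E,6E)-farnesyl]-3a,4,5,7a-tetrahydro-1-benzofuran-2(3H)-one
Conditions: Pd(PPh3)4 (5 mol%), THF, 25 → 45 °C
Reagents that add atoms: none
Why: Zerovalent palladium ionises the allylic C6–O bond with inversion and the tethered carboxylate returns with inversion at the other allyl terminus C7a (Tsuji–Trost-type allylic transposition, net suprafacial), so the strained bridged seven-membered lactone should contract to the five-membered lactone that the C3 tether can only fuse cis, which sets C7a and moves the alkene to C6=C7.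

Step 9
Reactants: 16 silyl-protected cis-fused lactone
Product: 17 (3aR,5S,7aR)-3a-[(2E,6E)-farnesyl]-5-hydroxy-3a,4,5,7a-tetrahydro-1-benzofuran-2(3H)-one
Conditions: TBAF, AcOH (1:1), THF, 0 → 25 °C
Reagents that add atoms: none
Why: Acetic-acid-buffered fluoride cleaves the secondary silyl ether through Si–F bond formation without opening the lactone or touching the triene, and the now allylic C5 carbinol keeps a configuration that is of no consequence for the last step.

Step 10
Reactants: 17 allylic alcohol
Product: 18 (3aR,7aR)-3a-[(2E,6E)-farnesyl]-3a,7a-dihydro-1-benzofuran-2,5(3H,4H)-dione (CNP0400313.1)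
Conditions: MnO2 (activated, 15 equiv), CH2Cl2, 25 °C
Reagents that add atoms: none
Why: Activated MnO2 oxidises the allylic alcohol chemoselectively to the enone, a neutral heterogeneous oxidation that leaves the lactone, the C7a stereocentre and the triene alone and cannot aromatise the ring because C3a is quaternary.

**Compound list**

1 | 2,6-dibromophenol | Oc1c(Br)cccc1Br | starting material
2 | (2E,6E)-farnesyl bromide | CC(C)=CCC/C(C)=C/CC/C(C)=C/CBr | starting material
3 | lithium 2-bromo-6-lithiophenolate | [Li]Oc1c(Br)cccc1[Li] | intermediate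
4 | 2-bromo-6-[(2E,6E)-farnesyl]phenol | CC(C)=CCC/C(C)=C/CC/C(C)=C/Cc1cccc(Br)c1O | intermediate
5 | β-propiolactone (oxetan-2-one) | O=C1CCO1 | starting material
6 | 3-{2-bromo-6-[(2E,6E)-farnesyl]phenoxy}propanoic acid | CC(C)=CCC/C(C)=C/CC/C(C)=C/Cc1cccc(Br)c1OCCC(O)=O | intermediate
7 | 3-{2-[(2E,6E)-farnesyl]-6-(4,4,5,5-tetramethyl-1,3,2-dioxaborolan-2-yl)phenoxy}propanoic acid | CC(C)=CCC/C(C)=C/CC/C(C)=C/Cc1cccc(B2OC(C)(C)C(C)(C)O2)c1OCCC(O)=O | intermediate
8 | 3-{2-hydroxy-6-[(2E,6E)-farnesyl]phenoxy}propanoic acid | CC(C)=CCC/C(C)=C/CC/C(C)=C/Cc1cccc(O)c1OCCC(O)=O | intermediate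
9 | (2R,2'R)-2,2'-[(2-iodo-1,3-phenylene)bis(oxy)]bis[N-(2,4,6-trimethylphenyl)propanamide] | C[C@@H](Oc1cccc(O[C@H](C)C(=O)Nc2c(C)cc(C)cc2C)c1I)C(=O)Nc1c(C)cc(C)cc1C | starting material
10 | (2R,2'R)-2,2'-{[2-(diacetoxy-λ3-iodanyl)-1,3-phenylene]bis(oxy)}bis[N-(2,4,6-trimethylphenyl)propanamide] | C[C@@H](Oc1cccc(O[C@H](C)C(=O)Nc2c(C)cc(C)cc2C)c1I(OC(C)=O)OC(C)=O)C(=O)Nc1c(C)cc(C)cc1C | intermediate
11 | tert-butyldimethyl(vinyloxy)silane | C=CO[Si](C)(C)C(C)(C)C | starting material
12 | (6R)-11-[(2E,6E)-farnesyl]-1,5-dioxaspiro[5.5]undeca-8,10-diene-2,7-dione (spiro-lactone masked o-benzoquinone; farnesyl on the diene carbon next to the ketal) | CC(C)=CCC/C(C)=C/CC/C(C)=C/CC1=CC=CC(=O)[C@@]12OCCC(=O)O2 | intermediate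
13 | (1S,2R,4S,8S)-8-(tert-butyldimethylsilyloxy)-1-[(2E,6E)-farnesyl]spiro[bicyclo[2.2.2]oct-5-ene-2,2'-[1,3]dioxane]-3,4'-dione (farnesyl on the bridgehead next to the ketal carbon; silyloxy syn to the alkene; ketal ether oxygen on the side of the C7–C8 bridge) | CC(C)=CCC/C(C)=C/CC/C(C)=C/C[C@]12C=C[C@H](C(=O)[C@@]13OCCC(=O)O3)[C@@H](O[Si](C)(C)C(C)(C)C)C2 | intermediate
14 | (1S,4R,7S)-7-(tert-butyldimethylsilyloxy)-4-[(2E,6E)-farnesyl]bicyclo[2.2.2]oct-5-en-2-one | CC(C)=CCC/C(C)=C/CC/C(C)=C/C[C@]12C=C[C@H](C(=O)C1)[C@@H](O[Si](C)(C)C(C)(C)C)C2 | intermediate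
15 | (1S,5R,8S)-8-(tert-butyldimethylsilyloxy)-5-[(2E,6E)-farnesyl]-2-oxabicyclo[3.2.2]non-6-en-3-one | CC(C)=CCC/C(C)=C/CC/C(C)=C/C[C@]12C=C[C@H](OC(=O)C1)[C@@H](O[Si](C)(C)C(C)(C)C)C2 | intermediate
16 | (3aR,5S,7aR)-5-(tert-butyldimethylsilyloxy)-3a-[(2E,6E)-farnesyl]-3a,4,5,7a-tetrahydro-1-benzofuran-2(3H)-one (cis-fused; silyloxy trans to the lactone) | CC(C)=CCC/C(C)=C/CC/C(C)=C/C[C@]12C[C@H](O[Si](C)(C)C(C)(C)C)C=C[C@H]1OC(=O)C2 | intermediate
17 | (3aR,5S,7aR)-3a-[(2E,6E)-farnesyl]-5-hydroxy-3a,4,5,7a-tetrahydro-1-benzofuran-2(3H)-one | CC(C)=CCC/C(C)=C/CC/C(C)=C/C[C@]12C[C@H](O)C=C[C@H]1OC(=O)C2 | intermediate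
18 | (3aR,7aR)-3a-[(2E,6E)-farnesyl]-3a,7a-dihydro-1-benzofuran-2,5(3H,4H)-dione (CNP0400313.1) | CC(C)=CCC/C(C)=C/CC/C(C)=C/C[C@]12CC(=O)C=C[C@H]1OC(=O)C2 | target

**Step count**

Total steps: 10. Longest linear sequence: 9 (steps 1–3 and 5–10, from 2,6-dibromophenol); step 4 is a one-step side branch that joins at step 5.

**Steps most likely to fail**

1. Step 5 (proposed new method). The silyl enol ether may be consumed by the iodane, the liberated acid or the fluorinated alcohol before the hindered dienone terminus captures it. Stereochemical fidelity can also leak at two points, reagent control at the ketal and facial control in the cycloaddition; both show up as low enantiomeric purity once the ketal is cut away. The fallback uses known reactions only, sets out from 8 and returns at 14. The dearomatisation is run without asymmetric induction, with PhI(OAc)2 in CH2Cl2 over NaHCO3 and 11 present in excess from the start, as is usual for capturing masked o-benzoquinones as they form. This gives 13 as a racemate with its mirror image, ent-adduct F1. SmI2 as in step 6 then gives 14 together with ent-ketone F2. TBAF/AcOH frees the carbinols as hydroxy ketone F3 and enantiomeric hydroxy ketone F4. A lipase (Burkholderia cepacia lipase, vinyl acetate, chosen by screening so that the unwanted enantiomer reacts) converts F4 into acetate F5. The untouched F3 is separated and resilylated (TBSCl, imidazole, DMF) to 14.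

2. Step 7. The tin Lewis acid may trigger cation–olefin cyclisation of the triene, or ionise the allylic lactone as it forms. The peroxide may attack the electron-rich alkenes, and the C3 methylene may migrate in competition with the bridgehead. The fallback sets out from 14 and returns at 16, so it also makes step 8 unnecessary. Direct irradiation (λ ≈ 300 nm, degassed benzene, 25 °C) causes the photochemical 1,3-acyl shift typical of β,γ-unsaturated bicyclic ketones: the acyl carbon C2 moves from C6 to C7a on the same face and the alkene moves to C6=C7, giving cis-fused cyclobutanone F6. Alkaline hydrogen peroxide (H2O2, NaOH, THF–MeOH, 0 °C, then acidification) then effects the strain-driven Baeyer–Villiger expansion of the cyclobutanone with migration of the more substituted C7a and retention, giving 16; the hydroperoxide anion spares the triene.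

3. Step 8. Ionisation may stall because the metal must bind the alkene face that the endo silyloxy group overhangs, and the π-allyl intermediate may lose a β-hydrogen to give a dienyl acid. The fallback sets out from 15 and returns at 16. Methanolysis (K2CO3, MeOH, 0 °C) opens the strained lactone to hydroxy ester F7, whose allylic C6 carbinol is on the face of the acetate arm. A catalytic oxo-rhenium reagent (Ph3SiOReO3, Et2O, 0 °C) transposes the allylic alcohol suprafacially through a [3,3] shift of its perrhenate ester. The C7a carbinol so formed is cis to the ester arm and lactonises (trace PPTS if needed) to 16, which pulls the equilibrium over.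

**Further compounds**

F1 | step 5 | (1R,2S,4R,8R)-8-(tert-butyldimethylsilyloxy)-1-[(2E,6E)-farnesyl]spiro[bicyclo[2.2.2]oct-5-ene-2,2'-[1,3]dioxane]-3,4'-dione (enantiomer of 13) | CC(C)=CCC/C(C)=C/CC/C(C)=C/C[C@@]12C=C[C@@H](C(=O)[C@]13OCCC(=O)O3)[C@H](O[Si](C)(C)C(C)(C)C)C2
F2 | step 5 | (1R,4S,7R)-7-(tert-butyldimethylsilyloxy)-4-[(2E,6E)-farnesyl]bicyclo[2.2.2]oct-5-en-2-one (enantiomer of 14) | CC(C)=CCC/C(C)=C/CC/C(C)=C/C[C@@]12C=C[C@@H](C(=O)C1)[C@H](O[Si](C)(C)C(C)(C)C)C2
F3 | step 5 | (1S,4R,7S)-4-[(2E,6E)-farnesyl]-7-hydroxybicyclo[2.2.2]oct-5-en-2-one | CC(C)=CCC/C(C)=C/CC/C(C)=C/C[C@]12C=C[C@H](C(=O)C1)[C@@H](O)C2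
F4 | step 5 | (1R,4S,7R)-4-[(2E,6E)-farnesyl]-7-hydroxybicyclo[2.2.2]oct-5-en-2-one | CC(C)=CCC/C(C)=C/CC/C(C)=C/C[C@@]12C=C[C@@H](C(=O)C1)[C@H](O)C2
F5 | step 5 | (1R,4S,7R)-7-acetoxy-4-[(2E,6E)-farnesyl]bicyclo[2.2.2]oct-5-en-2-one | CC(C)=CCC/C(C)=C/CC/C(C)=C/C[C@@]12C=C[C@@H](C(=O)C1)[C@H](OC(C)=O)C2
F6 | step 7 | (1R,3S,6R)-3-(tert-butyldimethylsilyloxy)-1-[(2E,6E)-farnesyl]bicyclo[4.2.0]oct-4-en-7-one | CC(C)=CCC/C(C)=C/CC/C(C)=C/C[C@]12C[C@H](O[Si](C)(C)C(C)(C)C)C=C[C@H]1C(=O)C2
F7 | step 8 | methyl 2-[(1R,4S,5S)-5-(tert-butyldimethylsilyloxy)-1-[(2E,6E)-farnesyl]-4-hydroxycyclohex-2-en-1-yl]acetate | CC(C)=CCC/C(C)=C/CC/C(C)=C/C[C@@]1(CC(=O)OC)C=C[C@H](O)[C@@H](O[Si](C)(C)C(C)(C)C)C1
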